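Assumption: the SMILES carries no descriptor for the C5–C5' axis, so the target is taken as the biaryl without defined axial configuration (the racemate if the axis is configurationally stable); no stereocentre has to be set.

## Structural features

The target is an unsymmetrical dimer of two 2-(2-phenylethyl)-4H-chromen-4-ones: unit A (benzo ring = ring A) carries a hydroxyl at C6, unit B (ring B) a hydroxyl at C8', and the two benzo rings are joined by one C5–C5' biaryl bond. C5 lies between C4a, which is peri to the C4 carbonyl, and the hydroxylated C6; C5' lies between C4a', peri to the C4' carbonyl, and C6'–H, and is para to the C8' hydroxyl. The axis therefore has three ortho substituents and two peri carbonyl groups; there is no stereocentre, and the axis is the only stereogenic element. Ring A is a hydroquinone pattern (O1 on C8a para to the oxygen on C6) with the acyl carbon on C4a; ring B is a catechol pattern (O1' on C8a', hydroxyl on C8'). Both biaryl carbons are ortho or para to a phenolic oxygen, so the bond unites two carbons of the same innate, nucleophilic polarity. Fragile points are the oxidisable hydroquinone-type ring A, the base-sensitive pyranones (acidic methylene on the C2 side chains, ring opening at C2) and the reducible C2=C3 bonds. The real difficulty is the congested C5–C5' bond at the correct position of each ring; the key step exploits that C5 sits between the acyl-bearing C4a and the hydroxyl-bearing C6 of a hydroquinone ring, which is exactly where a nucleophile enters a 2-acyl-1,4-benzoquinone, and that C5' is the para carbon of the C8' phenol.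

## Logic of the disconnections

In one sentence: the biaryl bond is made by redox-neutral conjugate C-arylation of 7 at its C3 by the para carbon of the free phenol 5, and the hydroquinone pattern of ring A appears by tautomerisation of the adduct.

10 to 8 and 2. The O1–C2 and C2–C3 bonds of the pyranone of unit A are cut (through 9). This reduces the second chromone to an acetyl group next to a free hydroxyl, and 2, which already builds unit B, serves a second time. The gain is that no protecting group enters the route after the key step. The forward demand is a crossed Claisen condensation at the enolate of an acetyl group with two ortho substituents, in the presence of three phenoxides, followed by acid closure of the pyranone.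

8 to 5 and 7 (key). The C5–C5' bond is cut. In 8 the ring A carbon of this bond lies between the acetyl-bearing carbon and a hydroxyl-bearing carbon of a hydroquinone, which is the adduct pattern of a nucleophile at C3 of 7. The ring B carbon is para to the free hydroxyl of 5. The gain is the largest of the route: a bond with three ortho substituents and two peri carbonyls is traced back to two pieces that carry no halogen, no boron and no protecting group, and the oxygen pattern and the acetyl group of ring A arrive in the same operation. The forward demand is attack by C5' of 5 (not by C7' or by oxygen) at C3 of 7, without redox exchange between product and 7.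

7 to 6. No carbon–carbon bond is cut; only the oxidation level changes. This reverses the polarity of the ring A carbon from nucleophilic (in 6) to electrophilic (in 7). The forward demand is a mild, anhydrous oxidation of a hydroquinone.

5 to 4, then to 1 and 2. The O–CH3 bond is cut first, so that the free phenol needed as the activating group in the key step is unmasked only after the pyranone is in place. Then the O1'–C2' and C2'–C3' bonds of the pyranone of unit B are cut (through 3), which leads to two commercial compounds. The forward demand is a crossed Claisen condensation at the dianion of 1, then acid closure.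

## Other disconnections considered

Alternative 1: the same C5–C5' bond cut as halide plus boronate, which is the first plan that comes to mind. The forward key step would be a Suzuki–Miyaura coupling of the bromide 5-bromo-6-methoxy-2-(2-phenylethyl)-4H-chromen-4-one A1 with the boronate 8-methoxy-2-(2-phenylethyl)-5-(4,4,5,5-tetramethyl-1,3,2-dioxaborolan-2-yl)-4H-chromen-4-one A2. It would give the dimethyl ether A3, and demethylation would follow.
- Structure: the three ortho substituents and two peri carbonyls of A3 are expected to slow transmetalation and reductive elimination.
- Mechanism: the boronate A2 sits peri to a carbonyl and is prone to protodeboronation.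
- Step economy: the bromide A1 and the boronate A2 need two chromone syntheses, two regioselective halogenations, two O-protections, a borylation and a final deprotection, about ten steps. The chosen plan uses the oxygen atoms already present as the activating groups and needs five.

Alternative 2: the C5–C5' bond cut as a direct oxidative cross-coupling of two free phenols, the monomer 6-hydroxy-2-(2-phenylethyl)-4H-chromen-4-one A4 and 5, with FeCl3 and tBuOOtBu, with PhI(OAc)2 or by anodic oxidation.
- This is the shortest route on paper, but nothing in the phenol A4 or in 5 enforces cross- over homo-coupling: both rings are acyl-deactivated phenols of similar, high oxidation potential.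
- C–O coupling and coupling at C7' of 5 compete.
- The product, with its hydroquinone-type ring A, is expected to be oxidised more easily than either monomer.
- The chosen plan is the controlled form of the same idea: one partner is oxidised beforehand to a defined quinone, so chemoselectivity and the position on ring A are fixed by structure.

Alternative 3: ring B built from a 2-pyrone, with cuts at C4a'–C5' and C6'–C7'. The forward key step would be a Diels–Alder reaction of the alkyne 5-ethynyl-6-methoxy-2-(2-phenylethyl)-4H-chromen-4-one A5 with the pyrone 3-acetyl-4,5-dimethoxy-2H-pyran-2-one A6 with loss of carbon dioxide. It would give the biaryl 5-(2-acetyl-3,4-dimethoxyphenyl)-6-methoxy-2-(2-phenylethyl)-4H-chromen-4-one A7, and the pyranone of unit B and three demethylations would follow.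
- The biaryl bond is never made by coupling, which is attractive.
- The pyrone A6 is not commercial and needs its own synthesis.
- The cycloaddition pairs the electron-poor, doubly ortho-hindered arylalkyne A5 with a push–pull pyrone, so it is electronically mismatched and would need high temperature.
- Its regiochemistry, which decides whether the biaryl A7 or its isomer forms, rests on small differences in orbital coefficients rather than on a structural lock.
- The route is expected to be about twice as long as the chosen one.

Key step: step 4

## Steps

Step 1
Reactants: 1 1-(2-hydroxy-3-methoxyphenyl)ethan-1-one; 2 methyl 3-phenylpropanoate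
Product: 4 8-methoxy-2-(2-phenylethyl)-4H-chromen-4-one, via 1,3-diketone 3 (not isolated)
Conditions: NaH (4 equiv), 2 (2 equiv), THF, reflux; then conc. HCl, MeOH, reflux
Reagents that add atoms: none
Why: Crossed Claisen condensation of the phenoxide–enolate dianion of 1 with ester 2 should give β-diketone 3; acid then closes the pyranone by attack of the phenol on the distal ketone and dehydration, the standard construction of 2-alkylchromones.

Step 2
Reactants: 4 8-methoxy-2-(2-phenylethyl)-4H-chromen-4-one
Product: 5 8-hydroxy-2-(2-phenylethyl)-4H-chromen-4-one
Conditions: BBr3 (3 equiv), CH2Cl2, −78 °C to rt; then H2O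
Reagents that add atoms: none
Why: Lewis acid cleavage of an aryl methyl ether; the chromone carbonyl only binds one equivalent of BBr3 reversibly, and the saturated side chain is inert.

Step 3
Reactants: 6 1-(2,5-dihydroxyphenyl)ethan-1-one
Product: 7 2-acetylcyclohexa-2,5-diene-1,4-dione
Conditions: Ag2O (2.5 equiv), MgSO4, CH2Cl2, rt, dark; filtration through Celite, used at once
Reagents that add atoms: none
Why: Oxidation of a hydroquinone to the 1,4-benzoquinone with Ag2O is a mild heterogeneous dehydrogenation; the drying agent removes the water formed, which would otherwise add to this doubly activated quinone.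

Step 4
Reactants: 5 8-hydroxy-2-(2-phenylethyl)-4H-chromen-4-one; 7 2-acetylcyclohexa-2,5-diene-1,4-dione
Product: 8 5-(2-acetyl-3,6-dihydroxyphenyl)-8-hydroxy-2-(2-phenylethyl)-4H-chromen-4-one
Conditions: 5 (1.2 equiv), Sc(OTf)3 (10 mol %), CH2Cl2/(CF3)2CHOH 4:1, −20 °C to rt, slow addition of 7, N2; then aq. Na2S2O4 wash
Reagents that add atoms: none
Why: Sc(OTf)3 chelates the acetyl oxygen and the C1 carbonyl of 7, which makes C3, the only ring carbon β to two carbonyl groups, the most electrophilic site; the para carbon C5' of phenol 5 attacks it in a Friedel–Crafts-type conjugate addition, the cyclohexadienone so formed rearomatises by proton loss and the chelated ene-trione tautomerises twice to the hydroquinone, so the C5–C5' bond is made with no net oxidant or reductant. The closest known reaction type is the acid-catalysed conjugate arylation of 2-acyl- and 2-alkoxycarbonyl-1,4-benzoquinones by naphthols and phenols, which gives 3-aryl-2-acylhydroquinones. No ring is closed and no stereocentre is formed; the new axis arises without control, which is all the unspecified target requires. Selectivity on the quinone (C3, not C5 or C6) is secured by the acetyl group. Selectivity on 5 requires reaction at C5' and not at C7' or at oxygen: both carbons are activated only by the C8' hydroxyl, and para attack is expected to prevail as it does in electrophilic substitution of 3-acylphenols, helped by hydrogen bonding of the hydroxyl to (CF3)2CHOH, which disfavours ortho delivery, while attack through oxygen is reversible under acid. Slow addition of 7 to an excess of 5 keeps the oxidising quinone away from product 8, and the dithionite wash returns any over-oxidised material to 8.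

Step 5
Reactants: 8 5-(2-acetyl-3,6-dihydroxyphenyl)-8-hydroxy-2-(2-phenylethyl)-4H-chromen-4-one; 2 methyl 3-phenylpropanoate
Product: 10 6-hydroxy-5-[8-hydroxy-4-oxo-2-(2-phenylethyl)-4H-chromen-5-yl]-2-(2-phenylethyl)-4H-chromen-4-one, via 1,3-diketone 9 (not isolated)
Conditions: LiN(SiMe3)2 (4.5 equiv), degassed THF, −78 to 0 °C, Ar; then 2 (2 equiv), 0 to 50 °C; then conc. HCl, MeOH, reflux
Reagents that add atoms: none
Why: Crossed Claisen condensation of polylithiated 8, the same reaction type as step 1: LiN(SiMe3)2 turns the three phenols into lithium phenoxides and the acetyl group into its enolate, whose terminal carbon lies outside the crowded biaryl plane and is acylated by ester 2, the methoxide set free deprotonating β-diketone 9 and so driving the equilibrium. Acid then closes the pyranone by attack of the ortho phenol on the distal ketone and dehydration, which gives 10 with both remaining hydroxyls free and no deprotection step.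

## Compound list

1 | 1-(2-hydroxy-3-methoxyphenyl)ethan-1-one | CC(=O)c1cccc(OC)c1O | starting material
2 | methyl 3-phenylpropanoate | COC(=O)CCc1ccccc1 | starting material
3 | 1-(2-hydroxy-3-methoxyphenyl)-5-phenylpentane-1,3-dione | COc1cccc(C(=O)CC(=O)CCc2ccccc2)c1O | intermediate
4 | 8-methoxy-2-(2-phenylethyl)-4H-chromen-4-one | COc1cccc2c(=O)cc(CCc3ccccc3)oc12 | intermediate
5 | 8-hydroxy-2-(2-phenylethyl)-4H-chromen-4-one | O=c1cc(CCc2ccccc2)oc2c(O)cccc12 | intermediate
6 | 1-(2,5-dihydroxyphenyl)ethan-1-one | CC(=O)c1cc(O)ccc1O | starting material
7 | 2-acetylcyclohexa-2,5-diene-1,4-dione | CC(=O)C1=CC(=O)C=CC1=O | intermediate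
8 | 5-(2-acetyl-3,6-dihydroxyphenyl)-8-hydroxy-2-(2-phenylethyl)-4H-chromen-4-one | CC(=O)c1c(O)ccc(O)c1-c1ccc(O)c2oc(CCc3ccccc3)cc(=O)c12 | intermediate
9 | 1-{3,6-dihydroxy-2-[8-hydroxy-4-oxo-2-(2-phenylethyl)-4H-chromen-5-yl]phenyl}-5-phenylpentane-1,3-dione | O=C(CC(=O)CCc1ccccc1)c1c(O)ccc(O)c1-c1ccc(O)c2oc(CCc3ccccc3)cc(=O)c12 | intermediate
10 | 6-hydroxy-5-[8-hydroxy-4-oxo-2-(2-phenylethyl)-4H-chromen-5-yl]-2-(2-phenylethyl)-4H-chromen-4-one | O=c1cc(CCc2ccccc2)oc2ccc(O)c(-c3ccc(O)c4oc(CCc5ccccc5)cc(=O)c34)c12 | target

## Step count and least certain steps

Total step count: 5. Longest linear sequence: 4 steps (steps 1, 2, 4, 5); step 3 is the side branch.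

Step 4 (key step). The most likely failure is carbon–carbon bond formation through the ortho carbon C7' of 5, or through oxygen, instead of through C5'. Both ring carbons are activated by the same hydroxyl, and only C5' is shielded by the peri carbonyl. A second failure is redox exchange between the product hydroquinone and unreacted 7.

The fallback sets out from 5 and comes back at 8. Ortho-selective bromination of 5 (N-bromosuccinimide, catalytic iPr2NH, CH2Cl2, 0 °C) would give 7-bromo-8-hydroxy-2-(2-phenylethyl)-4H-chromen-4-one F1, in which the competing ortho carbon is occupied. Union of F1 with 7 under the conditions of step 4 would give 5-(2-acetyl-3,6-dihydroxyphenyl)-7-bromo-8-hydroxy-2-(2-phenylethyl)-4H-chromen-4-one F2. Hydrodebromination of F2 (Pd(OAc)2, PPh3, HCO2H, Et3N, DMF, 60 °C) would return 8. Regiocontrol then rests on a blocking group and no longer on the para preference of the phenol.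

Step 5. The most likely failure is incomplete or misdirected acylation of the polyanion. The tetralithiated form of 8 may be poorly soluble, and the enolate sits on an acetyl group with two ortho substituents. Excess base can also deprotonate the C2' side-chain methylene of unit B or enolise ester 2. The hydroquinone phenoxides are oxidised by traces of oxygen.

The fallback sets out from 8 and comes back at 10, and replaces the intermolecular condensation by an intramolecular acyl transfer with the other phenols masked. Exhaustive acylation of 8 with 3-phenylpropanoyl chloride (4 equiv, Et3N, DMAP, CH2Cl2, 0 °C to rt, N2) would give 2-acetyl-3-[4-oxo-2-(2-phenylethyl)-8-(3-phenylpropanoyloxy)-4H-chromen-5-yl]-1,4-phenylene bis(3-phenylpropanoate) F3. Baker–Venkataraman rearrangement of F3 (LiN(SiMe3)2, THF, −78 to 0 °C) would move the acyl group ortho to the acetyl group onto carbon and give 4-hydroxy-3-(3-oxo-5-phenylpentanoyl)-2-[4-oxo-2-(2-phenylethyl)-8-(3-phenylpropanoyloxy)-4H-chromen-5-yl]phenyl 3-phenylpropanoate F4. Conc. HCl in MeOH at reflux would close the pyranone to 4-oxo-5-[4-oxo-2-(2-phenylethyl)-6-(3-phenylpropanoyloxy)-4H-chromen-5-yl]-2-(2-phenylethyl)-4H-chromen-8-yl 3-phenylpropanoate F5, and continued methanolysis of the two aryl esters in the same medium would give 10.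

Step 3. The most likely failure is decomposition of 7 during filtration and concentration (hydration, self-condensation, light-induced reactions), because the quinone carries an additional acceptor.

The fallback sets out from 6 and comes back at 8 without any isolated electrophile. 6 and 5 are stirred with Sc(OTf)3 in CH2Cl2/(CF3)2CHOH and Ag2O is added in portions, so that 7 is trapped by 5 as it forms. This is followed by the same reductive wash. The step becomes a dehydrogenative coupling whose selectivity rests on the much easier oxidation of the hydroquinone 6 compared with the monophenol 5. No new compound is made.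

Step 1. The most likely failure is self-condensation of ester 2 outrunning the crossed condensation at the poorly soluble disodium salt of 1.

The fallback sets out from 1 and comes back at 4. Acylation of 1 with 3-phenylpropanoyl chloride (Et3N, DMAP, CH2Cl2) would give 2-acetyl-6-methoxyphenyl 3-phenylpropanoate F6. Its Baker–Venkataraman rearrangement (LiN(SiMe3)2, THF, −78 to 0 °C) would give 3 by intramolecular acyl transfer, and HCl in MeOH would close it to 4.

## Further compounds

F1 | step 4 | 7-bromo-8-hydroxy-2-(2-phenylethyl)-4H-chromen-4-one | O=c1cc(CCc2ccccc2)oc2c(O)c(Br)ccc12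
F2 | step 4 | 5-(2-acetyl-3,6-dihydroxyphenyl)-7-bromo-8-hydroxy-2-(2-phenylethyl)-4H-chromen-4-one | CC(=O)c1c(O)ccc(O)c1-c1cc(Br)c(O)c2oc(CCc3ccccc3)cc(=O)c12
F3 | step 5 | 2-acetyl-3-[4-oxo-2-(2-phenylethyl)-8-(3-phenylpropanoyloxy)-4H-chromen-5-yl]-1,4-phenylene bis(3-phenylpropanoate) | CC(=O)c1c(OC(=O)CCc2ccccc2)ccc(OC(=O)CCc2ccccc2)c1-c1ccc(OC(=O)CCc2ccccc2)c2oc(CCc3ccccc3)cc(=O)c12
F4 | step 5 | 4-hydroxy-3-(3-oxo-5-phenylpentanoyl)-2-[4-oxo-2-(2-phenylethyl)-8-(3-phenylpropanoyloxy)-4H-chromen-5-yl]phenyl 3-phenylpropanoate | O=C(CC(=O)CCc1ccccc1)c1c(O)ccc(OC(=O)CCc2ccccc2)c1-c1ccc(OC(=O)CCc2ccccc2)c2oc(CCc3ccccc3)cc(=O)c12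
F5 | step 5 | 4-oxo-5-[4-oxo-2-(2-phenylethyl)-6-(3-phenylpropanoyloxy)-4H-chromen-5-yl]-2-(2-phenylethyl)-4H-chromen-8-yl 3-phenylpropanoate | O=c1cc(CCc2ccccc2)oc2ccc(OC(=O)CCc3ccccc3)c(-c3ccc(OC(=O)CCc4ccccc4)c4oc(CCc5ccccc5)cc(=O)c34)c12
F0 | step 3 | none | none
F6 | step 1 | 2-acetyl-6-methoxyphenyl 3-phenylpropanoate | CC(=O)c1cccc(OC)c1OC(=O)CCc1ccccc1
A1 | alternative 1 | 5-bromo-6-methoxy-2-(2-phenylethyl)-4H-chromen-4-one | COc1ccc2oc(CCc3ccccc3)cc(=O)c2c1Br
A2 | alternative 1 | 8-methoxy-2-(2-phenylethyl)-5-(4,4,5,5-tetramethyl-1,3,2-dioxaborolan-2-yl)-4H-chromen-4-one | COc1ccc(B2OC(C)(C)C(C)(C)O2)c2c(=O)cc(CCc3ccccc3)oc12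
A3 | alternative 1 | 6-methoxy-5-[8-methoxy-4-oxo-2-(2-phenylethyl)-4H-chromen-5-yl]-2-(2-phenylethyl)-4H-chromen-4-one | COc1ccc2oc(CCc3ccccc3)cc(=O)c2c1-c1ccc(OC)c2oc(CCc3ccccc3)cc(=O)c12
A4 | alternative 2 | 6-hydroxy-2-(2-phenylethyl)-4H-chromen-4-one | O=c1cc(CCc2ccccc2)oc2ccc(O)cc12
A5 | alternative 3 | 5-ethynyl-6-methoxy-2-(2-phenylethyl)-4H-chromen-4-one | COc1ccc2oc(CCc3ccccc3)cc(=O)c2c1C#C
A6 | alternative 3 | 3-acetyl-4,5-dimethoxy-2H-pyran-2-one | O=C1OC=C(OC)C(OC)=C1C(C)=O
A7 | alternative 3 | 5-(2-acetyl-3,4-dimethoxyphenyl)-6-methoxy-2-(2-phenylethyl)-4H-chromen-4-one | COc1ccc2oc(CCc3ccccc3)cc(=O)c2c1-c1ccc(OC)c(OC)c1C(C)=O
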